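Start from a ratio: once step 4 has balanced, J stands to Q as 1.3, so reckon Q and J as one pool, a pre-equilibrium.

- larch: L 14 mM; D 14.0 mM; time 40 h
- cedar: L 14 mM; D 7.00 mM; time 40 h

    L + Q → L.Q (k1 = 0.070 /M/min)
    L + D → Q + G (k2 = 0.39 /M/min)
    Q ⇌ E (K3 = 150, k3 = 2.9 × 10⁻⁵ /min)
    Q ⇌ J (K4 = 1.3, k4 = 0.0015 /min)

- percent here means L units held: one L.Q counts as two
- run time (larch): 40 h

- which of the two there is more of at the end, counted by the L in each, larch (J / L.Q)
- which of the two there is more of at the end, counted by the L in each, cedar (J / L.Q)
- final J, as a percentage of the L charged, in larch
- final J, as a percentage of the L charged, in cedar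

1. Check that the balance comes quickly. Step 4 relaxes with a half-life of 4.35 h, shorter than the 40 h of the run. Step 3 needs 16.5 d, longer than the run, so leave E aside.

2. Name the free share, the part of the pool standing as Q: one over one plus the ratio, 43.5%. J holds the rest, 56.5%.

3. Estimate cedar. D is the limiting reagent, so the pool reaches at most 50.0% of the L charged, and J 28.3%.

4. Object: in cedar the spare L, 7.00 mM, eats Q. The pool drains at k1 times L times the free share, 0.0128 /h, so reckon that 60.0% of it survives the run.

5. Object again: that drain spends L too, so cedar's L falls. Take the mean L as 5.60 mM. Now reckon that 66.4% survives, which gives J 18.8% and L.Q, counted double, 33.6%. Commit to L.Q in cedar.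

6. Estimate larch. Take L and D in larch as falling together, on the time scale 3.05 h, and the pool as growing while L falls. Summing L times the free pool over the run, a fraction 13.4% of the charge is lost as L.Q.

7. Object: each loss also takes an L away from D, so in larch the pool is short by twice that fraction and stands at 73.2%. That gives J 41.4% against L.Q 26.8%. Commit to J in larch.

8. The forecast gives J in larch and L.Q in cedar, with J at 40% in larch and 18% in cedar, on the ground for cedar that “the excess L keeps eating Q throughout the run”. My reckoning names the same winners, with J at 41.4% in larch and 18.8% in cedar.

9. The simulation gives larch J 40.3% against L.Q 24.0%, and cedar J 18.0% against L.Q 36.3%. The forecast held on all four answers.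

10. Read larch at the end: J 40.3% and Q 31.4% put J's part of the two at 56.2%, against the 56.5% reckoned. Take away the way back from J to Q, and larch J rises from 40.3% to 71.3%.

11. Carry the free share to cedar read at 4.0 d. Hold L at its 32.0% of the charge and drain J from 18.0%, which leaves 11.4%. That flask gives 12.1%, with L down to 23%.

The rate constants are invented; the rest is arithmetic.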